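**Plan**

- Labels used below: dioxane ring O1–O2–C3–C4–C5–C6 (C3 carries the propanoate arm with α‑carbon Cα, C6 is the quaternary carbon); side chain C1′–C13′ counted from C6, with stereocentres C4′ and C8′.
- Retrosynthesis: the ring is cut at O2–C3 and C4–C5 (one‑pot radical/polar annulation of a C5 iodide with a four‑carbon vinyl sulfone), then the chain at C6′–C7′ (Wittig olefination, then diimide), then the two tertiary C–OO bonds (epoxide perhydrolysis).
- Enabling feature: C3 lies β to the ester carbonyl, so O2–C3 is a conjugate‑addition bond. The C4–C5 ethano bridge joins that acceptor to a primary carbon on the fully substituted peroxide carbon C6, so C5 can act as a primary β‑peroxyalkyl radical and C4 as the CH2 end of a radical acceptor.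
- Forward: a remote C9 peroxy aldehyde (from 6‑methylhept‑5‑en‑2‑one) and a central phosphonium/epoxide fragment (from (S)‑citronellyl bromide) are joined and the new alkene reduced; the ring‑end epoxide is perhydrolysed and C5 becomes an iodide; the only ring is closed in the last step, which also frees the remote hydroperoxide.
- Stereochemistry: C8′ from a catalytic asymmetric Corey–Chaykovsky epoxidation followed by perhydrolysis with inversion; C4′ from the chiral pool; C6 from Sharpless epoxidation, hydride opening with retention and perhydrolysis with inversion; C3 and Cα in the key step under substrate control.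

Key step: step 17

Remark: in step 1 the sense of induction of the lanthanum–lithium binaphtholate catalyst is assumed; the ligand antipode is taken if the opposite epoxide results.

**Step 1**
Reactants: 1 6‑methylhept‑5‑en‑2‑one
Product: 2 (2R)‑2‑methyl‑2‑(4‑methylpent‑3‑en‑1‑yl)oxirane
Conditions: Me3S(O)I, NaH, LaLi3(C20H12O2)3 [(R)‑binaphtholate complex, 5 mol %], (2,4,6‑(MeO)3C6H2)3P=O (5 mol %), 5 Å MS, THF, rt
Reagents that add atoms: trimethylsulfoxonium iodide, C[S+](C)(C)=O.[I-]
Why: Catalytic asymmetric Corey–Chaykovsky epoxidation of a methyl ketone; the heterobimetallic catalyst binds ketone and ylide and tells the methyl from the primary alkyl group, which sets the precursor of C8′ as (R).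

**Step 2**
Reactants: 2 (2R)‑2‑methyl‑2‑(4‑methylpent‑3‑en‑1‑yl)oxirane
Product: 3 (2S)‑2‑hydroperoxy‑2,6‑dimethylhept‑5‑en‑1‑ol
Conditions: H2O2 (anhydrous, in Et2O), H3PMo12O40 (cat.), Et2O, 0 °C → rt
Reagents that add atoms: hydrogen peroxide, OO
Why: Acid‑catalysed perhydrolysis of a 2,2‑disubstituted epoxide; H2O2 should attack the tertiary carbon anti to the C–O bond (borderline SN2, inversion), which gives the C8′ configuration of the target, the alkene being left alone in the cold.

**Step 3**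
Reactants: 3 (2S)‑2‑hydroperoxy‑2,6‑dimethylhept‑5‑en‑1‑ol
Product: 4 (2S)‑2‑[(tert‑butyldiphenylsilyl)peroxy]‑2,6‑dimethylhept‑5‑en‑1‑ol
Conditions: tBuPh2SiCl (1.05 equiv), imidazole, CH2Cl2, −20 → 0 °C
Reagents that add atoms: tert‑butylchlorodiphenylsilane, CC(C)(C)[Si](Cl)(c1ccccc1)c1ccccc1
Why: Chemoselective O‑silylation; the more acidic, α‑effect hydroperoxy oxygen should react before the neopentyl‑type alcohol, and the bulky diphenylsilyl peroxide is chosen to survive the acid of step 12.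

**Step 4**
Reactants: 4 (2S)‑2‑[(tert‑butyldiphenylsilyl)peroxy]‑2,6‑dimethylhept‑5‑en‑1‑ol
Product: 5 (2S)‑2‑[(tert‑butyldiphenylsilyl)peroxy]‑2,6‑dimethylhept‑5‑enal
Conditions: Dess–Martin periodinane, CH2Cl2, 0 °C → rt
Reagents that add atoms: none
Why: Dess–Martin oxidation of the primary alcohol; the aldehyde has no α‑hydrogen, so neither epimerisation nor β‑elimination of the peroxide is possible.

**Step 5**
Reactants: 6 (S)‑citronellyl bromide, (6S)‑8‑bromo‑2,6‑dimethyloct‑2‑ene
Product: 7 (2E,6S)‑8‑bromo‑2,6‑dimethyloct‑2‑en‑1‑ol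
Conditions: SeO2 (cat.), tBuOOH, CH2Cl2, 0 °C → rt
Reagents that add atoms: tert‑butyl hydroperoxide, CC(C)(C)OO
Why: Selenium dioxide‑catalysed allylic hydroxylation (ene reaction, then [2,3]‑sigmatropic shift) should oxidise the (E)‑methyl group of the isopropylidene unit selectively and leave the bromide alone.

**Step 6**
Reactants: 7 (2E,6S)‑8‑bromo‑2,6‑dimethyloct‑2‑en‑1‑ol
Product: 8 [(2R,3R)‑3‑[(3S)‑5‑bromo‑3‑methylpentyl]‑2‑methyloxiran‑2‑yl]methanol
Conditions: Ti(OiPr)4 (cat.), D‑(−)‑diethyl tartrate (cat.), tBuOOH, 4 Å MS, CH2Cl2, −20 °C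
Reagents that add atoms: tert‑butyl hydroperoxide, CC(C)(C)OO
Why: Sharpless asymmetric epoxidation of an (E)‑2‑methylalk‑2‑en‑1‑ol; the D‑tartrate ligand controls the face and fixes the quaternary carbon that becomes C6.

**Step 7**
Reactants: 8 [(2R,3R)‑3‑[(3S)‑5‑bromo‑3‑methylpentyl]‑2‑methyloxiran‑2‑yl]methanol
Product: 9 (2S,6S)‑8‑bromo‑2,6‑dimethyloctane‑1,2‑diol
Conditions: LiBH4, Ti(OiPr)4, benzene–THF, rt
Reagents that add atoms: none
Why: Ti(OiPr)4‑directed hydride opening of a 2,3‑epoxy alcohol at C3, the carbon remote from the hydroxymethyl group; the tertiary C–O bond and its configuration are retained, and LiBH4 should not reduce the bromide at rt.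

**Step 8**
Reactants: 9 (2S,6S)‑8‑bromo‑2,6‑dimethyloctane‑1,2‑diol
Product: 11 (2S)‑2‑[(4S)‑6‑bromo‑4‑methylhexyl]‑2‑methyloxirane, via primary tosylate 10 (not isolated)
Conditions: NaH, 1‑(p‑toluenesulfonyl)imidazole, THF, 0 °C → rt
Reagents that add atoms: none
Why: One‑pot selective sulfonylation of the primary hydroxyl and 3‑exo‑tet closure by the tertiary alkoxide (Williamson‑type) give the terminal epoxide with retention at the quaternary carbon.

**Step 9**
Reactants: 11 (2S)‑2‑[(4S)‑6‑bromo‑4‑methylhexyl]‑2‑methyloxirane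
Product: 12 {(3S)‑3‑methyl‑6‑[(2S)‑2‑methyloxiran‑2‑yl]hexyl}triphenylphosphonium bromide
Conditions: PPh3, MeCN, 80 °C
Reagents that add atoms: triphenylphosphine, c1ccc(cc1)P(c1ccccc1)c1ccccc1
Why: SN2 quaternisation of the phosphine by the primary bromide; a 2,2‑disubstituted epoxide should be inert to the neutral phosphine at this temperature.

**Step 10**
Reactants: 12 {(3S)‑3‑methyl‑6‑[(2S)‑2‑methyloxiran‑2‑yl]hexyl}triphenylphosphonium bromide; 5 (2S)‑2‑[(tert‑butyldiphenylsilyl)peroxy]‑2,6‑dimethylhept‑5‑enal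
Product: 14 (2S)‑2‑[(4S,6Z,8S)‑8‑[(tert‑butyldiphenylsilyl)peroxy]‑4,8,12‑trimethyltrideca‑6,11‑dien‑1‑yl]‑2‑methyloxirane, via phosphonium ylide 13 (not isolated)
Conditions: NaN(SiMe3)2, THF, −78 °C; then 5, −78 → 0 °C
Reagents that add atoms: none
Why: Wittig olefination of the non‑enolisable α‑peroxy aldehyde with a non‑stabilised ylide (Z expected, geometry irrelevant); epoxide and bulky silyl peroxide should tolerate the ylide in the cold, and no stereocentre is touched.

**Step 11**
Reactants: 14 (2S)‑2‑[(4S,6Z,8S)‑8‑[(tert‑butyldiphenylsilyl)peroxy]‑4,8,12‑trimethyltrideca‑6,11‑dien‑1‑yl]‑2‑methyloxirane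
Product: 15 (2S)‑2‑[(4S,8R)‑8‑[(tert‑butyldiphenylsilyl)peroxy]‑4,8,12‑trimethyltridec‑11‑en‑1‑yl]‑2‑methyloxirane
Conditions: 2‑nitrobenzenesulfonyl hydrazide, Et3N, CH2Cl2, rt
Reagents that add atoms: none
Why: Diimide reduction (concerted syn transfer of H2) should take the 1,2‑disubstituted alkene well before the trisubstituted one and does not cleave O–O bonds or epoxides.

**Step 12**
Reactants: 15 (2S)‑2‑[(4S,8R)‑8‑[(tert‑butyldiphenylsilyl)peroxy]‑4,8,12‑trimethyltridec‑11‑en‑1‑yl]‑2‑methyloxirane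
Product: 16 (2R,6R,10R)‑10‑[(tert‑butyldiphenylsilyl)peroxy]‑2‑hydroperoxy‑2,6,10,14‑tetramethylpentadec‑13‑en‑1‑ol
Conditions: H2O2 (anhydrous, in Et2O), H3PMo12O40 (cat.), Et2O, 0 °C → rt
Reagents that add atoms: hydrogen peroxide, OO
Why: Second epoxide perhydrolysis, as in step 2; inversion at the quaternary carbon should turn the (S)‑epoxide into the hydroperoxide with the C6 configuration of the target, the bulky silyl peroxide and the alkene being expected to survive.

**Step 13**
Reactants: 16 (2R,6R,10R)‑10‑[(tert‑butyldiphenylsilyl)peroxy]‑2‑hydroperoxy‑2,6,10,14‑tetramethylpentadec‑13‑en‑1‑ol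
Product: 17 (2R,6R,10R)‑2‑[(tert‑butyldimethylsilyl)peroxy]‑10‑[(tert‑butyldiphenylsilyl)peroxy]‑2,6,10,14‑tetramethylpentadec‑13‑en‑1‑ol
Conditions: tBuMe2SiCl (1.05 equiv), imidazole, CH2Cl2, −20 → 0 °C
Reagents that add atoms: tert‑butylchlorodimethylsilane, CC(C)(C)[Si](C)(C)Cl
Why: Chemoselective O‑silylation of the hydroperoxide as in step 3; capping the O–O–H group removes the weak O–H bond that would quench the radical of step 17.

**Step 14**
Reactants: 17 (2R,6R,10R)‑2‑[(tert‑butyldimethylsilyl)peroxy]‑10‑[(tert‑butyldiphenylsilyl)peroxy]‑2,6,10,14‑tetramethylpentadec‑13‑en‑1‑ol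
Product: 19 (2R,6R,10R)‑2‑[(tert‑butyldimethylsilyl)peroxy]‑10‑[(tert‑butyldiphenylsilyl)peroxy]‑1‑iodo‑2,6,10,14‑tetramethylpentadec‑13‑ene, via primary triflate 18 (not isolated)
Conditions: Tf2O, 2,6‑lutidine, CH2Cl2, −78 °C; then Bu4NI, −78 °C → rt
Reagents that add atoms: tetrabutylammonium iodide, CCCC[N+](CCCC)(CCCC)CCCC.[I-]
Why: Sulfonylation and SN2 displacement by iodide; a triflate is used because only a very good leaving group is displaced at a β,β‑disubstituted primary carbon, and the quaternary stereocentre is not involved.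

**Step 15**
Reactants: 20 methyl 2‑(triphenylphosphoranylidene)propanoate; 21 acetyl chloride
Product: 23 methyl 2‑methylbuta‑2,3‑dienoate, via ketene 22 (not isolated)
Conditions: Et3N, CH2Cl2, 0 °C → rt
Reagents that add atoms: none
Why: Wittig reaction of the stabilised ylide with ketene, formed from acetyl chloride and Et3N, is the standard allenoate synthesis.

**Step 16**
Reactants: 23 methyl 2‑methylbuta‑2,3‑dienoate
Product: 24 methyl 2‑methyl‑3‑(phenylsulfonyl)but‑3‑enoate (racemic)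
Conditions: PhSO2Na, AcOH, MeOH, 0 °C → rt
Reagents that add atoms: sodium benzenesulfinate, [Na+].[O-]S(=O)c1ccccc1
Why: Conjugate addition of the sulfinate sulfur to the central allene carbon and kinetic protonation at Cα should give the deconjugated 1,1‑disubstituted vinyl sulfone; its stereocentre is destroyed in step 17.

**Step 17**
Reactants: 19 (2R,6R,10R)‑2‑[(tert‑butyldimethylsilyl)peroxy]‑10‑[(tert‑butyldiphenylsilyl)peroxy]‑1‑iodo‑2,6,10,14‑tetramethylpentadec‑13‑ene; 24 methyl 2‑methyl‑3‑(phenylsulfonyl)but‑3‑enoate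
Product: 27 methyl (2R)‑2‑[(3S,6R)‑6‑[(4R,8R)‑8‑hydroperoxy‑4,8,12‑trimethyltridec‑11‑en‑1‑yl]‑6‑methyl‑1,2‑dioxan‑3‑yl]propanoate, via sulfone adduct 25 (not isolated), via hydroperoxy enoate 26 (not isolated)
Conditions: (i) 24 (1.3 equiv), (Me3Si)3SiH (slow addition), Et3B (cat.), air, toluene, 0 °C → rt; (ii) same flask, DBU, THF, 0 °C; (iii) Bu4NF·3H2O, THF–CF3CH2OH, 0 °C → rt
Reagents that add atoms: none
Why: Proposed new method: (Me3Si)3Si• abstracts iodine from 19 and the primary C5 radical, which has a silylperoxy group on the neighbouring carbon, should add to the CH2 end of vinyl sulfone 24 (Giese addition, C4–C5 bond) before it attacks its own O–O bond, hydrogen transfer then giving 25; DBU expels benzenesulfinate by E1cB to unveil the (E)‑2‑methylalk‑2‑enoate, and fluoride removes both silyl groups so that the C6 peroxide anion adds to C3 (O2–C3 bond) while the remote hydroperoxide is set free. The closest known reaction types are the Giese trapping of β‑peroxyalkyl radicals (from reduction of peroxymercurials) by electron‑poor alkenes, radical addition to vinyl sulfones followed by sulfinate elimination, and the base‑mediated cyclisation of hydroperoxy enoates to 1,2‑dioxan‑3‑yl alkanoates. The only ring closes in the 6‑exo‑trig mode (hetero‑Michael addition) through a chair with the C1′ chain on C6 and the enoate arm equatorial and the C6 methyl axial, which should favour (3S) from the fixed (6R) centre; anti addition of O2 and of the proton from CF3CH2OH across the (E)‑alkene gives (R) at Cα. The step needs chemoselectivity at the radical stage (secured by the fast addition of alkyl radicals to vinyl sulfones, the slow silane feed and the capped O–O–H groups) and diastereoselectivity at C3 and Cα, which rests only on the slight equatorial preference of the long chain over methyl and on the alkene geometry and is expected to be modest; the isomers are diastereomers, should be separable by chromatography, and the unwanted ones can be re‑equilibrated with DBU by retro‑addition.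

**Compound list**

1 | 6‑methylhept‑5‑en‑2‑one | CC(=O)CCC=C(C)C | starting material
2 | (2R)‑2‑methyl‑2‑(4‑methylpent‑3‑en‑1‑yl)oxirane | C1[C@@](C)(CCC=C(C)C)O1 | intermediate
3 | (2S)‑2‑hydroperoxy‑2,6‑dimethylhept‑5‑en‑1‑ol | OC[C@](C)(CCC=C(C)C)OO | intermediate
4 | (2S)‑2‑[(tert‑butyldiphenylsilyl)peroxy]‑2,6‑dimethylhept‑5‑en‑1‑ol | OC[C@](C)(CCC=C(C)C)OO[Si](c1ccccc1)(c1ccccc1)C(C)(C)C | intermediate
5 | (2S)‑2‑[(tert‑butyldiphenylsilyl)peroxy]‑2,6‑dimethylhept‑5‑enal | O=C[C@](C)(CCC=C(C)C)OO[Si](c1ccccc1)(c1ccccc1)C(C)(C)C | intermediate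
6 | (S)‑citronellyl bromide, (6S)‑8‑bromo‑2,6‑dimethyloct‑2‑ene | CC(C)=CCC[C@H](C)CCBr | starting material
7 | (2E,6S)‑8‑bromo‑2,6‑dimethyloct‑2‑en‑1‑ol | OC/C(C)=C/CC[C@H](C)CCBr | intermediate
8 | [(2R,3R)‑3‑[(3S)‑5‑bromo‑3‑methylpentyl]‑2‑methyloxiran‑2‑yl]methanol | OC[C@@]1(C)O[C@@H]1CC[C@H](C)CCBr | intermediate
9 | (2S,6S)‑8‑bromo‑2,6‑dimethyloctane‑1,2‑diol | OC[C@](C)(CCC[C@H](C)CCBr)O | intermediate
10 | (2S,6S)‑8‑bromo‑2‑hydroxy‑2,6‑dimethyloctyl 4‑methylbenzenesulfonate | Cc1ccc(cc1)S(=O)(=O)OC[C@](C)(CCC[C@H](C)CCBr)O | intermediate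
11 | (2S)‑2‑[(4S)‑6‑bromo‑4‑methylhexyl]‑2‑methyloxirane | C1[C@](C)(CCC[C@H](C)CCBr)O1 | intermediate
12 | {(3S)‑3‑methyl‑6‑[(2S)‑2‑methyloxiran‑2‑yl]hexyl}triphenylphosphonium bromide | [Br-].C1[C@](C)(CCC[C@H](C)CC[P+](c2ccccc2)(c2ccccc2)c2ccccc2)O1 | intermediate
13 | ylide of 12, {(3S)‑3‑methyl‑6‑[(2S)‑2‑methyloxiran‑2‑yl]hexylidene}triphenylphosphorane | C1[C@](C)(CCC[C@H](C)CC=P(c2ccccc2)(c2ccccc2)c2ccccc2)O1 | intermediate
14 | (2S)‑2‑[(4S,6Z,8S)‑8‑[(tert‑butyldiphenylsilyl)peroxy]‑4,8,12‑trimethyltrideca‑6,11‑dien‑1‑yl]‑2‑methyloxirane | C1[C@](C)(CCC[C@H](C)C/C=C\[C@](C)(CCC=C(C)C)OO[Si](c2ccccc2)(c2ccccc2)C(C)(C)C)O1 | intermediate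
15 | (2S)‑2‑[(4S,8R)‑8‑[(tert‑butyldiphenylsilyl)peroxy]‑4,8,12‑trimethyltridec‑11‑en‑1‑yl]‑2‑methyloxirane | C1[C@](C)(CCC[C@H](C)CCC[C@](C)(CCC=C(C)C)OO[Si](c2ccccc2)(c2ccccc2)C(C)(C)C)O1 | intermediate
16 | (2R,6R,10R)‑10‑[(tert‑butyldiphenylsilyl)peroxy]‑2‑hydroperoxy‑2,6,10,14‑tetramethylpentadec‑13‑en‑1‑ol | OC[C@@](C)(CCC[C@H](C)CCC[C@](C)(CCC=C(C)C)OO[Si](c1ccccc1)(c1ccccc1)C(C)(C)C)OO | intermediate
17 | (2R,6R,10R)‑2‑[(tert‑butyldimethylsilyl)peroxy]‑10‑[(tert‑butyldiphenylsilyl)peroxy]‑2,6,10,14‑tetramethylpentadec‑13‑en‑1‑ol | OC[C@@](C)(CCC[C@H](C)CCC[C@](C)(CCC=C(C)C)OO[Si](c1ccccc1)(c1ccccc1)C(C)(C)C)OO[Si](C)(C)C(C)(C)C | intermediate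
18 | trifluoromethanesulfonate of 17 (primary O–SO2CF3, stereocentres as in 17) | FC(F)(F)S(=O)(=O)OC[C@@](C)(CCC[C@H](C)CCC[C@](C)(CCC=C(C)C)OO[Si](c1ccccc1)(c1ccccc1)C(C)(C)C)OO[Si](C)(C)C(C)(C)C | intermediate
19 | (2R,6R,10R)‑2‑[(tert‑butyldimethylsilyl)peroxy]‑10‑[(tert‑butyldiphenylsilyl)peroxy]‑1‑iodo‑2,6,10,14‑tetramethylpentadec‑13‑ene | IC[C@@](C)(CCC[C@H](C)CCC[C@](C)(CCC=C(C)C)OO[Si](c1ccccc1)(c1ccccc1)C(C)(C)C)OO[Si](C)(C)C(C)(C)C | intermediate
20 | methyl 2‑(triphenylphosphoranylidene)propanoate | COC(=O)C(C)=P(c1ccccc1)(c1ccccc1)c1ccccc1 | starting material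
21 | acetyl chloride | CC(=O)Cl | starting material
22 | ketene | C=C=O | intermediate
23 | methyl 2‑methylbuta‑2,3‑dienoate | COC(=O)C(C)=C=C | intermediate
24 | methyl 2‑methyl‑3‑(phenylsulfonyl)but‑3‑enoate (racemic) | COC(=O)C(C)C(=C)S(=O)(=O)c1ccccc1 | intermediate
25 | Giese adduct: methyl 2‑methyl‑3‑(phenylsulfonyl)alkanoate carrying the bis(silylperoxy) chain of 19 on C4 (mixture at C3 and Cα, other centres as in 19) | COC(=O)C(C)C(CC[C@@](C)(CCC[C@H](C)CCC[C@](C)(CCC=C(C)C)OO[Si](c1ccccc1)(c1ccccc1)C(C)(C)C)OO[Si](C)(C)C(C)(C)C)S(=O)(=O)c1ccccc1 | intermediate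
26 | methyl (2E,6R,10R,14R)‑6,14‑dihydroperoxy‑2,6,10,14,18‑pentamethylnonadeca‑2,17‑dienoate | COC(=O)/C(C)=C/CC[C@@](C)(CCC[C@H](C)CCC[C@](C)(CCC=C(C)C)OO)OO | intermediate
27 | methyl (2R)‑2‑[(3S,6R)‑6‑[(4R,8R)‑8‑hydroperoxy‑4,8,12‑trimethyltridec‑11‑en‑1‑yl]‑6‑methyl‑1,2‑dioxan‑3‑yl]propanoate | COC(=O)[C@H](C)[C@@H]1CC[C@@](C)(CCC[C@H](C)CCC[C@](C)(CCC=C(C)C)OO)OO1 | target

**Step count and risks**

Total step count: 17. Longest linear sequence: 11 steps (from 6 through steps 5–14 and 17).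

Steps most likely to fail:

1. Step 17 (Proposed new method). The C5 radical may substitute at its own O–O bond (epoxide formation) or be reduced before it adds; base may turn left‑over 24 back into the allenoate, which would compete for the peroxide anions; facial selectivity at C3 and Cα may be poor. Fallback with known chemistry, from 17 to 27: Dess–Martin oxidation of 17 gives the α‑peroxy aldehyde F1. Wittig reaction with the ylide made from [(2E)‑4‑methoxy‑3‑methyl‑4‑oxobut‑2‑en‑1‑yl]triphenylphosphonium bromide and NaN(SiMe3)2 gives the dienoate F2. Diimide (2‑nitrobenzenesulfonyl hydrazide, Et3N) should reduce only the disubstituted C4=C5 bond and give the bis‑silyl enoate F3. Bu4NF in THF–CF3CH2OH then removes both silyl groups and the hydroperoxy enoate cyclises by the known 6‑exo hetero‑Michael addition to 27. The C–C bond is thus made by polar olefination and reduction instead of by a radical; C3/Cα isomers are still separated by chromatography.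

2. Step 13 (the same issue applies to step 3). Competitive silylation of the primary alcohol, or silyl transfer between the two oxygens, would give mixtures. Fallback, from 16 to 17: the alcohol is masked first by an enzyme that does not touch the tertiary hydroperoxide. Immobilised Candida antarctica lipase B with vinyl acetate in tBuOMe acetylates only the primary hydroxyl and gives the acetate F4; tBuMe2SiCl and imidazole then silylate the only free O–H and give the silyl peroxide acetate F5; the same lipase in tBuOMe–MeOH removes the acetate under neutral conditions and returns 17.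

3. Step 1. Insufficient enantioselectivity or the wrong sense of induction with this dialkyl ketone would compromise C8′. Fallback, from 1 to 2: uncatalysed Corey–Chaykovsky epoxidation (Me3S(O)I, NaH, DMSO) gives the racemic epoxide F6. Kinetic resolution with a bacterial epoxide hydrolase that prefers (S)‑2‑methyl‑2‑alkyloxiranes (whole cells, buffer pH 8) hydrolyses the (S)‑enantiomer at its CH2 carbon and leaves 2, which is separated from the diol by chromatography.

**Further compounds**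

F1 | step 17 | (2R,6R,10R)‑2‑[(tert‑butyldimethylsilyl)peroxy]‑10‑[(tert‑butyldiphenylsilyl)peroxy]‑2,6,10,14‑tetramethylpentadec‑13‑enal | O=C[C@@](C)(CCC[C@H](C)CCC[C@](C)(CCC=C(C)C)OO[Si](c1ccccc1)(c1ccccc1)C(C)(C)C)OO[Si](C)(C)C(C)(C)C
F2 | step 17 | methyl (2E,4E)‑2‑methylalka‑2,4‑dienoate from F1, 6‑O–O–SiMe2tBu and 14‑O–O–SiPh2tBu (stereocentres as in 17) | COC(=O)/C(C)=C/C=C/[C@@](C)(CCC[C@H](C)CCC[C@](C)(CCC=C(C)C)OO[Si](c1ccccc1)(c1ccccc1)C(C)(C)C)OO[Si](C)(C)C(C)(C)C
F3 | step 17 | bis‑silyl derivative of 26 (6‑O–O–SiMe2tBu, 14‑O–O–SiPh2tBu, 2E) | COC(=O)/C(C)=C/CC[C@@](C)(CCC[C@H](C)CCC[C@](C)(CCC=C(C)C)OO[Si](c1ccccc1)(c1ccccc1)C(C)(C)C)OO[Si](C)(C)C(C)(C)C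
F4 | step 13 | primary acetate of 16 | CC(=O)OC[C@@](C)(CCC[C@H](C)CCC[C@](C)(CCC=C(C)C)OO[Si](c1ccccc1)(c1ccccc1)C(C)(C)C)OO
F5 | step 13 | primary acetate of 17 | CC(=O)OC[C@@](C)(CCC[C@H](C)CCC[C@](C)(CCC=C(C)C)OO[Si](c1ccccc1)(c1ccccc1)C(C)(C)C)OO[Si](C)(C)C(C)(C)C
F6 | step 1 | racemic 2‑methyl‑2‑(4‑methylpent‑3‑en‑1‑yl)oxirane | CC(C)=CCCC1(C)CO1
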